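Retrosynthesis: the hemiaminal C–OH is removed as water, so that lactam C5 and its benzylic CH2 become an exocyclic C=C inside the 13-membered ring; that C=C is cut (C5 phosphonate + aryl aldehyde), then the ketone–lactam C3 bond (Claisen acylation), the aryl ether C–O bond (SNAr), and the two ring A bonds formed by an intramolecular Diels–Alder reaction.
Forward: ring C is the starting cyclohexanone; both side chains are grown on it; the Diels–Alder reaction closes rings A and B together; the aryl ether and the phosphonolactam are attached; the olefination closes the cyclophane; hydration gives the hemiaminal.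
Stereochemistry: a chiral lithium amide desymmetrises the meso ketone; the two ring C side chains become equatorial by equilibration; the carbinol comes from a ligand-controlled alkynylation; the four ring A/B centres come from the endo cycloaddition of an E,Z-diene; the hemiaminal carbon and lactam C3 settle thermodynamically at the end.
Enabling feature: lactam C5 is a hemiaminal carbon that carries the benzylic CH2 of the para-phenylene ring; its dehydrated form is a 5-benzylidene lactam whose C5=CH bond lies in the macrocycle and is an olefination retron.

Key step: step 20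

Assumption: the sense of induction of the lithium amide (step 1) and of the ProPhenol ligand (step 8) is assigned by analogy with the accepted models for these reagents; if either proves opposite, its mirror image is used.

Step 1
Reactants: 1 cis-3,5-dimethylcyclohexanone
Product: 2 (3S,5R)-3,5-dimethyl-1-(trimethylsilyloxy)cyclohex-1-ene
Conditions: (S,S)-bis(1-phenylethyl)amine, n-BuLi, LiCl, Me3SiCl (internal quench), THF, −78 °C
Reagents that add atoms: chlorotrimethylsilane, C[Si](C)(C)Cl
Why: Enantiotopos-selective deprotonation of a conformationally locked meso cyclohexanone by a C2-symmetric chiral lithium amide under internal Me3SiCl quench (asymmetric enolisation) removes one of the two axial α-hydrogens, so that the position of the enol double bond relative to the two cis methyl groups stores the absolute configuration of the whole route.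

Step 2
Reactants: 2 enol silane
Product: 3 (2S,3S,5R)-2-(1,3-dioxolan-2-yl)-3,5-dimethylcyclohexan-1-one
Conditions: 2-methoxy-1,3-dioxolane, Me3SiOTf (5 mol%), CH2Cl2, −78 °C; then K2CO3 (cat.), MeOH, 23 °C
Reagents that add atoms: 2-methoxy-1,3-dioxolane, COC1OCCO1
Why: Lewis acid-catalysed condensation of an enol silane with an orthoformate (Mukaiyama-type acetal aldol through the 1,3-dioxolan-2-ylium ion) installs the future carbinol carbon at the aldehyde oxidation level at low temperature, where the silyl group does not migrate, and the new α-stereocentre, being epimerisable, is equilibrated by K2CO3 in MeOH to the equatorial position trans to the neighbouring methyl group.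

Step 3
Reactants: 3 keto acetal
Product: 4 methyl enol ether 2-[2-(methoxymethylidene)-4,6-dimethylcyclohexyl]-1,3-dioxolane (ring stereocentres as in 3; E/Z mixture)
Conditions: MeOCH2PPh3Cl, KOtBu, THF, 0 → 23 °C
Reagents that add atoms: (methoxymethyl)triphenylphosphonium chloride, COC[P+](c1ccccc1)(c1ccccc1)c1ccccc1.[Cl-]
Why: Wittig methoxymethylenation of the ketone homologates the carbonyl carbon by one carbon, and once the carbonyl is gone the adjacent acetal-bearing stereocentre can no longer epimerise.

Step 4
Reactants: 4 methyl enol ether
Product: 5 (1R,2R,3S,5R)-2-(1,3-dioxolan-2-yl)-3,5-dimethylcyclohexane-1-carbaldehyde (all four substituents equatorial)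
Conditions: 0.5 M HCl, THF, 0 °C; then K2CO3 (cat.), MeOH, 23 °C
Reagents that add atoms: water, O
Why: Enol ether hydrolysis (C-protonation, then loss of methanol) is much faster than ionisation of the cyclic acetal in cold dilute acid, and the new formyl-bearing stereocentre is then equilibrated by base to the equatorial aldehyde trans to the dioxolanyl group (thermodynamic control, the minor axial epimer being recyclable).

Step 5
Reactants: 5 acetal aldehyde
Product: 6 (E)-3-[(1S,2R,3S,5R)-2-(1,3-dioxolan-2-yl)-3,5-dimethylcyclohexyl]prop-2-enal
Conditions: Ph3P=CHCHO, toluene, 80 °C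
Reagents that add atoms: (triphenylphosphoranylidene)acetaldehyde, O=CC=P(c1ccccc1)(c1ccccc1)c1ccccc1
Why: Wittig olefination with the stabilised formylmethylene ylide gives the E-enal and adds the two inner diene carbons, the unhindered equatorial aldehyde being the faster-reacting epimer.

Step 6
Reactants: 6 enal
Product: 7 dienyne acetal (the cyclohexane of 6 carrying a (1E,3Z)-6-(triisopropylsilyl)hexa-1,3-dien-5-yn-1-yl group in place of the propenal chain)
Conditions: 1,3-bis(triisopropylsilyl)propyne, n-BuLi, THF, −78 °C; then 6, −78 → 23 °C
Reagents that add atoms: 1,3-bis(triisopropylsilyl)propyne, CC(C)[Si](C(C)C)(C(C)C)CC#C[Si](C(C)C)(C(C)C)C(C)C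
Why: Peterson olefination of the enal with the lithiated 1,3-bis(silyl)propyne proceeds through the β-silyl alkoxide that eliminates syn to the Z-enyne, the bulky triisopropylsilyl groups being the source of the Z preference, so that the diene terminus carries a slim alkynyl group as the latent vinyl group on its inner side.

Step 7
Reactants: 7 dienyne acetal
Product: 8 dienyne aldehyde (dioxolane of 7 replaced by an equatorial formyl group)
Conditions: 1 M HCl, THF, 23 °C
Reagents that add atoms: water, O
Why: Acid-catalysed acetal hydrolysis frees the aldehyde while the silyl alkyne and the dienyne are inert to dilute aqueous acid, and the hindered aldehyde keeps its equatorial, more stable configuration.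

Step 8
Reactants: 8 dienyne aldehyde
Product: 9 methyl (4S)-4-hydroxy-4-[dienynyl-dimethylcyclohexyl]but-2-ynoate (ring as in 8)
Conditions: methyl propiolate, Me2Zn, (R,R)-ProPhenol (20 mol%), Ph3P=O (40 mol%), toluene, 4 °C
Reagents that add atoms: methyl propiolate, C#CC(=O)OC
Why: Catalytic asymmetric alkynylation of an aldehyde with a zinc acetylide held by the dinuclear zinc complex of ProPhenol adds methyl propiolate to one carbonyl face under ligand control, since the α-carbon of 8 with its two similar ring branches exerts little bias of its own, which sets the (4S) carbinol that later becomes the aryl ether carbon and turns the minor enantiomer of 8 into a separable diastereomer.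

Step 9
Reactants: 9 hydroxy ynoate
Product: 10 methyl (2E,4R)-4-hydroxy-4-[dienynyl-dimethylcyclohexyl]but-2-enoate (same spatial arrangement at the carbinol as in 9)
Conditions: NaAlH2(OCH2CH2OMe)2, THF, −72 °C; aqueous Rochelle salt work-up
Reagents that add atoms: none
Why: Alkoxide-directed trans-hydroalumination of the γ-hydroxy ynoate followed by protonolysis gives the E-enoate, and at −72 °C neither the ester nor the remote silyl enyne is reduced.

Step 10
Reactants: 10 hydroxy trienynoate
Product: 11 tricyclic hydroxy ester (6-5-6 decahydrofluorene, rings A/B and B/C trans-fused, triisopropylsilylethynyl on the allylic ring A carbon trans to the neighbouring methyl ester, ring B hydroxyl cis to the ester-bearing carbon and trans to the adjacent ring C carbon)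
Conditions: Et2AlCl (3 equiv), CH2Cl2, −78 → 23 °C; 1 M HCl work-up
Reagents that add atoms: none
Why: Lewis acid-promoted intramolecular Diels–Alder reaction of a terminally activated trienoate closes rings A and B with the ester endo (trans A/B fusion), the E,Z-diene delivers the alkynyl group trans to both the ester and the ring C carbon, and the diene adds to the enoate face that keeps the diene, the aluminium alkoxide and the dienophile chain pseudo-equatorial on the forming cyclopentane of the trans-diequatorial cyclohexane, which sets the four new stereocentres relative to ring C.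

Step 11
Reactants: 11 tricyclic silyl alkyne
Product: 12 tricyclic terminal alkyne (ethynyl in place of the silylethynyl group of 11)
Conditions: Bu4NF, THF, 0 °C
Reagents that add atoms: none
Why: Fluoride-induced protodesilylation cleaves the C(sp)–Si bond and leaves the ester, the alcohol and the ring alkene untouched.

Step 12
Reactants: 12 tricyclic terminal alkyne
Product: 13 tricyclic vinyl hydroxy ester (vinyl in place of the ethynyl group of 12)
Conditions: H2 (1 atm), Pd/CaCO3 poisoned with Pb(OAc)2, quinoline, EtOAc, 23 °C
Reagents that add atoms: none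
Why: Lindlar semihydrogenation reduces the terminal alkyne to the vinyl group and stops there, the disubstituted ring A alkene being far less reactive on the poisoned catalyst.

Step 13
Reactants: 13 tricyclic vinyl hydroxy ester
Product: 14 lithium salt of the tricyclic hydroxy acid
Conditions: LiOH·H2O (1.05 equiv), THF/MeOH/H2O, 40 °C; evaporation, toluene azeotrope
Reagents that add atoms: lithium hydroxide, [Li+].[OH-]
Why: Saponification of the methyl ester gives the carboxylate, which is kept as its lithium salt so that the hydroxyl and carboxyl groups never meet acid and cannot lactonise, while the ester-bearing carbon already has its most stable all-trans configuration and is not at risk under base.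

Step 14
Reactants: 14 lithium hydroxy carboxylate; 15 4-fluorobenzaldehyde
Product: 16 tricyclic 4-formylphenyl ether carboxylic acid
Conditions: NaH, DMF, 0 °C; then 15, 0 → 23 °C; 1 M HCl work-up
Reagents that add atoms: none
Why: Nucleophilic aromatic substitution (addition–elimination) of the formyl-activated aryl fluoride by the secondary sodium alkoxide forms the aryl ether with retention at the carbinol carbon, because the C–O bond of the alcohol is not broken, and the carboxylate is a spectator that also prevents lactonisation.

Step 15
Reactants: 16 aryl ether aldehyde acid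
Product: 17 tricyclic acid with the aryl aldehyde masked as its 1,3-dioxolane
Conditions: ethylene glycol, HC(OEt)3, p-TsOH·H2O (cat.), CH2Cl2, 23 °C; then Et3N
Reagents that add atoms: ethane-1,2-diol, OCCO
Why: Acid-catalysed acetalisation with the orthoformate as water scavenger masks the aryl aldehyde against the enolate of step 19, and the hindered carboxylic acid is not esterified at room temperature.

Step 16
Reactants: 18 succinimide
Product: 19 5-ethoxypyrrolidin-2-one (racemic)
Conditions: NaBH4, EtOH, 0 °C, ethanolic HCl added dropwise; then HCl to pH 3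
Reagents that add atoms: ethanol, CCO
Why: Partial reduction of the cyclic imide by NaBH4 at controlled acidity gives the hydroxy lactam, which ethanol captures through the N-acyliminium ion as the stable ethoxy lactam.

Step 17
Reactants: 19 5-ethoxypyrrolidin-2-one
Product: 20 diethyl (5-oxopyrrolidin-2-yl)phosphonate (racemic)
Conditions: P(OEt)3, BF3·OEt2, CH2Cl2, 0 → 23 °C
Reagents that add atoms: triethyl phosphite, CCOP(OCC)OCC
Why: The Lewis acid regenerates the N-acyliminium ion, which triethyl phosphite traps in a Michaelis–Arbuzov-type amidoalkylation to give the α-amido phosphonate.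

Step 18
Reactants: 20 phosphonolactam
Product: 21 tert-butyl 2-(diethoxyphosphoryl)-5-oxopyrrolidine-1-carboxylate (racemic)
Conditions: Boc2O, 4-(dimethylamino)pyridine (cat.), Et3N, CH2Cl2, 23 °C
Reagents that add atoms: di-tert-butyl dicarbonate, CC(C)(C)OC(=O)OC(=O)OC(C)(C)C
Why: N-Acylation of the lactam nitrogen with Boc2O under nucleophilic catalysis gives the imide-type carbamate, which acidifies the C3 and C5 hydrogens for the two later deprotonations.

Step 19
Reactants: 17 dioxolane-protected tricyclic acid; 21 N-Boc phosphonolactam
Product: 24 tricyclic 4-formylphenyl ether acylated at C3 of the N-Boc 5-(diethoxyphosphoryl)pyrrolidin-2-one (mixture of diastereomers at lactam C3 and C5), via acyl imidazole 22 (not isolated), via dioxolane-protected keto lactam 23 (not isolated)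
Conditions: 17, 1,1'-carbonyldiimidazole, THF, 23 °C; added to 21 (2.5 equiv), LiN(SiMe3)2 (2.5 equiv), THF, −78 → −20 °C; then 1 M HCl, THF, 0 → 23 °C
Reagents that add atoms: 1,1'-carbonyldiimidazole, O=C(n1ccnc1)n1ccnc1 (atoms kept in 22 only); water, O
Why: Crossed Claisen condensation: the lithium enolate formed at C3, the most acidic position of the N-Boc lactam, attacks the acyl imidazole, the excess enolate deprotonates the β-keto lactam so that the acylation is irreversible, and dilute acid in the work-up hydrolyses the dioxolane; the lactam C3 and C5 centres arise as a mixture that is of no consequence because C5 becomes trigonal and C3 equilibrates later.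

Step 20
Reactants: 24 phosphonate aldehyde
Product: 25 N-Boc anhydro macrocycle (5-benzylidene lactam para-cyclophane, aryl group cis to lactam C4)
Conditions: KN(SiMe3)2 (2.2 equiv), THF, slow addition of 24 to 0.5 mM, −78 → 0 °C; aqueous NH4Cl
Reagents that add atoms: none
Why: The first equivalent of KN(SiMe3)2 turns the β-keto lactam into its potassium enolate, which is a spectator, and the second removes the C5 hydrogen flanked by the phosphoryl group and the N-Boc nitrogen; this carbanion adds to the aryl aldehyde and the β-oxido phosphonate collapses through the oxaphosphetane with loss of diethyl phosphate to the enamide C=C bond (intramolecular Horner–Wadsworth–Emmons olefination). The closest known reactions are the olefination of aldehydes with 5-phosphoryl pyrrolidin-2-ones and related α-amido phosphonates to 5-ylidene lactams, and macrocyclic Horner–Wadsworth–Emmons ring closures. The 13-membered para-cyclophane ring closes by attack of the lactam C5 carbanion on the aldehyde carbon (13-exo-trig addition) followed by irreversible syn-elimination, so the ring-forming bond is the new C=C bond. No stereocentre is formed: the ring allows only the alkene geometry with the aryl group cis to lactam C4, and all diastereomers of 24 at lactam C3 and C5 converge on one product. The step needs ring closure to outrun intermolecular olefination, which is secured by slow addition at high dilution and by the aryl ether and the carbon bearing the keto lactam arm being held cis on ring B so that the chain ends lie close; the order of acidities (β-dicarbonyl first, then C5) secures the chemoselective deprotonation.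

Step 21
Reactants: 25 N-Boc anhydro macrocycle
Product: 26 target
Conditions: CF3CO2H/H2O/CH2Cl2, 0 → 23 °C
Reagents that add atoms: water, O
Why: Acid cleaves the Boc group and protonates the enamide at the benzylic carbon, water adds reversibly to the N-acyliminium ion and so relieves the strain of the two trigonal ring atoms, and both the hemiaminal carbon and the epimerisable lactam C3 settle under thermodynamic control in the configuration of the natural product.

Compound list
1 | cis-3,5-dimethylcyclohexanone (meso) | C[C@H]1CC(=O)C[C@@H](C)C1 | starting material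
2 | (3S,5R)-3,5-dimethyl-1-(trimethylsilyloxy)cyclohex-1-ene | C[Si](C)(C)OC1C[C@H](C)C[C@H](C)C=1 | intermediate
3 | (2S,3S,5R)-2-(1,3-dioxolan-2-yl)-3,5-dimethylcyclohexan-1-one, all substituents equatorial | O=C1C[C@H](C)C[C@H](C)[C@H]1C2OCCO2 | intermediate
4 | 2-[2-(methoxymethylidene)-4,6-dimethylcyclohexyl]-1,3-dioxolane, ring stereocentres as in 3, E/Z mixture | COC=C1C[C@H](C)C[C@H](C)[C@H]1C2OCCO2 | intermediate
5 | (1R,2R,3S,5R)-2-(1,3-dioxolan-2-yl)-3,5-dimethylcyclohexane-1-carbaldehyde, all substituents equatorial | O=C[C@@H]1C[C@H](C)C[C@H](C)[C@H]1C2OCCO2 | intermediate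
6 | (E)-3-[(1S,2R,3S,5R)-2-(1,3-dioxolan-2-yl)-3,5-dimethylcyclohexyl]prop-2-enal | O=C/C=C/[C@@H]1C[C@H](C)C[C@H](C)[C@H]1C2OCCO2 | intermediate
7 | dienyne acetal: ring of 6 with a (1E,3Z)-6-(triisopropylsilyl)hexa-1,3-dien-5-yn-1-yl group | CC(C)[Si](C(C)C)(C(C)C)C#C/C=C\C=C\[C@@H]1C[C@H](C)C[C@H](C)[C@H]1C2OCCO2 | intermediate
8 | dienyne aldehyde: 7 with an equatorial formyl group in place of the dioxolane | CC(C)[Si](C(C)C)(C(C)C)C#C/C=C\C=C\[C@@H]1C[C@H](C)C[C@H](C)[C@H]1C=O | intermediate
9 | methyl (4S)-4-hydroxybut-2-ynoate carrying the dienynyl-dimethylcyclohexyl ring of 8 at C4 | CC(C)[Si](C(C)C)(C(C)C)C#C/C=C\C=C\[C@@H]1C[C@H](C)C[C@H](C)[C@H]1[C@H](O)C#CC(=O)OC | intermediate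
10 | methyl (2E,4R)-4-hydroxybut-2-enoate carrying the same ring at C4 | CC(C)[Si](C(C)C)(C(C)C)C#C/C=C\C=C\[C@@H]1C[C@H](C)C[C@H](C)[C@H]1[C@H](O)/C=C/C(=O)OC | intermediate
11 | tricyclic hydroxy methyl ester with triisopropylsilylethynyl group, trans-anti-trans decahydrofluorene, all nine stereocentres as in the target | CC(C)[Si](C(C)C)(C(C)C)C#C[C@@H]1C=C[C@H]2[C@@H]3C[C@H](C)C[C@H](C)[C@H]3[C@H](O)[C@@H]2[C@H]1C(=O)OC | intermediate
12 | tricyclic hydroxy methyl ester with ethynyl group | C#C[C@@H]1C=C[C@H]2[C@@H]3C[C@H](C)C[C@H](C)[C@H]3[C@H](O)[C@@H]2[C@H]1C(=O)OC | intermediate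
13 | tricyclic hydroxy methyl ester with vinyl group | C=C[C@@H]1C=C[C@H]2[C@@H]3C[C@H](C)C[C@H](C)[C@H]3[C@H](O)[C@@H]2[C@H]1C(=O)OC | intermediate
14 | lithium salt of the tricyclic hydroxy acid | C=C[C@@H]1C=C[C@H]2[C@@H]3C[C@H](C)C[C@H](C)[C@H]3[C@H](O)[C@@H]2[C@H]1C(=O)[O-].[Li+] | intermediate
15 | 4-fluorobenzaldehyde | O=Cc1ccc(F)cc1 | starting material
16 | tricyclic 4-formylphenyl ether carboxylic acid | C=C[C@@H]1C=C[C@H]2[C@@H]3C[C@H](C)C[C@H](C)[C@H]3[C@H](Oc3ccc(C=O)cc3)[C@@H]2[C@H]1C(=O)O | intermediate
17 | tricyclic 4-(1,3-dioxolan-2-yl)phenyl ether carboxylic acid | C=C[C@@H]1C=C[C@H]2[C@@H]3C[C@H](C)C[C@H](C)[C@H]3[C@H](Oc3ccc(C4OCCO4)cc3)[C@@H]2[C@H]1C(=O)O | intermediate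
18 | succinimide | O=C1CCC(=O)N1 | starting material
19 | 5-ethoxypyrrolidin-2-one, racemic | CCOC1CCC(=O)N1 | intermediate
20 | diethyl (5-oxopyrrolidin-2-yl)phosphonate, racemic | CCOP(=O)(OCC)C1CCC(=O)N1 | intermediate
21 | tert-butyl 2-(diethoxyphosphoryl)-5-oxopyrrolidine-1-carboxylate, racemic | CCOP(=O)(OCC)C1CCC(=O)N1C(=O)OC(C)(C)C | intermediate
22 | acyl imidazole of 17 | C=C[C@@H]1C=C[C@H]2[C@@H]3C[C@H](C)C[C@H](C)[C@H]3[C@H](Oc3ccc(C4OCCO4)cc3)[C@@H]2[C@H]1C(=O)n1ccnc1 | intermediate
23 | dioxolane-protected β-keto lactam, mixture at lactam C3 and C5 | C=C[C@@H]1C=C[C@H]2[C@@H]3C[C@H](C)C[C@H](C)[C@H]3[C@H](Oc3ccc(C4OCCO4)cc3)[C@@H]2[C@H]1C(=O)C1CC(P(=O)(OCC)OCC)N(C(=O)OC(C)(C)C)C1=O | intermediate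
24 | phosphonate aldehyde (key-step precursor), mixture at lactam C3 and C5 | C=C[C@@H]1C=C[C@H]2[C@@H]3C[C@H](C)C[C@H](C)[C@H]3[C@H](Oc3ccc(C=O)cc3)[C@@H]2[C@H]1C(=O)C1CC(P(=O)(OCC)OCC)N(C(=O)OC(C)(C)C)C1=O | intermediate
25 | N-Boc anhydro macrocycle (5-benzylidene lactam para-cyclophane) | C=C[C@@H]1C=C[C@H]2[C@@H]3C[C@H](C)C[C@H](C)[C@H]3[C@@H]3Oc4ccc(cc4)/C=C4/N(C(=O)OC(C)(C)C)C(=O)[C@@H](C4)C(=O)[C@@H]1[C@H]23 | intermediate
26 | target | C=C[C@@H]1C=C[C@H]2[C@@H]3C[C@H](C)C[C@H](C)[C@H]3[C@@H]3Oc4ccc(cc4)C[C@@]4(O)C[C@H](C(=O)N4)C(=O)[C@@H]1[C@H]23 | target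

Total step count: 21. Longest linear sequence: 18 steps (steps 1–15 and 19–21); the lactam arm is 3 steps (16–18).

Steps most likely to fail

Step 20. Ring closure may lose to intermolecular olefination, giving oligomers, because the transition state to the strained 13-membered cyclophane with two trigonal ring atoms is slow; the dianion may also be quenched before it cyclises. The fallback reverses the order of the two unions and sets out from 16 and 21. Lactam 21 is converted with two equivalents of KN(SiMe3)2 into its C3,C5-dianion, whose later-formed and more basic C5 carbanion olefinates the aryl aldehyde of 16 (present as its carboxylate) to give benzylidene lactam acid F1; the enamide geometry can be equilibrated with a trace of iodine. The acid is activated with 1,1'-carbonyldiimidazole to acyl imidazole F2, which is added slowly to LiN(SiMe3)2 at high dilution so that the lactam C3 enolate is acylated intramolecularly. The ring is then closed at the ketone–C3 bond by a macrocyclic Claisen condensation, and the route is rejoined at 25.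

Step 10. The cycloaddition may be sluggish or poorly endo- and face-selective because the Z-configured diene terminus reaches the s-cis conformation less easily, and the Lewis acid may isomerise the dienyne instead. The fallback sets out from 10. The carbinol is oxidised with Dess–Martin periodinane to keto enoate F3, whose doubly activated, fumaroyl-type double bond should cyclise thermally in toluene at 23–60 °C to tricyclic keto ester F4. The ring B ketone is then reduced with NaBH4 and CeCl3·7H2O, hydride arriving on the face away from the ester-bearing carbon, and the route is rejoined at 11.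

Step 19. C-acylation may be slow at the hindered acyl imidazole, so that proton transfer or O-acylation of the lactam enolate takes over. The fallback sets out from 17. The acid is reduced with LiAlH4 to primary alcohol F5 and oxidised with Dess–Martin periodinane to aldehyde F6. Aldol addition of the lithium enolate of 21 gives β-hydroxy lactam F7, and a second Dess–Martin oxidation gives 23, which is hydrolysed with dilute HCl as in step 19; the route is rejoined at 24.

Further compounds
F1 | step 20 | N-Boc 5-benzylidene lactam joined through the para-phenylene ether to the tricyclic carboxylic acid (aryl cis to lactam C4) | C=C[C@@H]1C=C[C@H]2[C@@H]3C[C@H](C)C[C@H](C)[C@H]3[C@H](Oc3ccc(/C=C4\CCC(=O)N4C(=O)OC(C)(C)C)cc3)[C@@H]2[C@H]1C(=O)O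
F2 | step 20 | acyl imidazole of F1 | C=C[C@@H]1C=C[C@H]2[C@@H]3C[C@H](C)C[C@H](C)[C@H]3[C@H](Oc3ccc(/C=C4\CCC(=O)N4C(=O)OC(C)(C)C)cc3)[C@@H]2[C@H]1C(=O)n1ccnc1
F3 | step 10 | methyl (E)-4-oxobut-2-enoate carrying the dienynyl-dimethylcyclohexyl ring of 10 at C4 | CC(C)[Si](C(C)C)(C(C)C)C#C/C=C\C=C\[C@@H]1C[C@H](C)C[C@H](C)[C@H]1C(=O)/C=C/C(=O)OC
F4 | step 10 | tricyclic keto ester (ring B ketone in place of the carbinol of 11) | CC(C)[Si](C(C)C)(C(C)C)C#C[C@@H]1C=C[C@H]2[C@@H]3C[C@H](C)C[C@H](C)[C@H]3C(=O)[C@@H]2[C@H]1C(=O)OC
F5 | step 19 | primary alcohol from reduction of 17 | C=C[C@@H]1C=C[C@H]2[C@@H]3C[C@H](C)C[C@H](C)[C@H]3[C@H](Oc3ccc(C4OCCO4)cc3)[C@@H]2[C@H]1CO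
F6 | step 19 | tricyclic aldehyde from oxidation of F5 | C=C[C@@H]1C=C[C@H]2[C@@H]3C[C@H](C)C[C@H](C)[C@H]3[C@H](Oc3ccc(C4OCCO4)cc3)[C@@H]2[C@H]1C=O
F7 | step 19 | β-hydroxy lactam from aldol addition of 21 to F6, mixture of diastereomers | C=C[C@@H]1C=C[C@H]2[C@@H]3C[C@H](C)C[C@H](C)[C@H]3[C@H](Oc3ccc(C4OCCO4)cc3)[C@@H]2[C@H]1C(O)C1CC(P(=O)(OCC)OCC)N(C(=O)OC(C)(C)C)C1=O
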